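## Retrosynthetic overview

1. Target 19 ⇐ 18 by a last-step Schenck ene reaction of singlet oxygen at the C7=C8 alkene (C8–OOH, 6E alkene).
2. 18 ⇐ 17 (lactone enolate methylation, C15) ⇐ macrocyclic homoallylic alcohol 13 by a transannular, orthoester-tethered 6-exo radical cyclisation (C1–C15 bond, δ-lactone, C1). This is the proposed new step.
3. 13 ⇐ acyclic diene 12 by ring-closing metathesis (C1=C14).
4. 12 ⇐ (2E,6E)-farnesol 1: two Sharpless epoxidations with the same tartrate (C11/C12, then C3/C4), vinyl–copper couplings at C13 and C2, and a Payne rearrangement that inverts C3.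
5. Ring order: C11–C12 oxirane first, 14-membered carbocycle second, δ-lactone last.

Assumption: commercial (2E,6E)-farnesol is used as the single-isomer starting material. Cembrane numbering is used throughout (ring C1–C14; C15–C17 lactone carbons; C18, C19, C20 the methyls on C4, C8, C12).

## Route

Step 1
Reactants: 1 (2E,6E)-farnesol
Product: 2 tert-butyl(diphenyl)[(2E,6E)-3,7,11-trimethyldodeca-2,6,10-trienyloxy]silane
Conditions: TBDPSCl, imidazole, DMF, 0 °C to rt
Reagents that add atoms: tert-butyl(chloro)diphenylsilane CC(C)(C)[Si](Cl)(c1ccccc1)c1ccccc1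
Why: Standard silylation of the primary allylic alcohol, chosen because a silyl ether (unlike an allylic acetate) survives the later copper/Grignard step; no stereocentre is formed.

Step 2
Reactants: 2 tert-butyl(diphenyl)[(2E,6E)-3,7,11-trimethyldodeca-2,6,10-trienyloxy]silane
Product: 3 (2E,6E,10E)-12-(tert-butyldiphenylsilyloxy)-2,6,10-trimethyldodeca-2,6,10-trien-1-ol
Conditions: SeO2 (0.2 equiv), t-BuOOH (3 equiv), salicylic acid (0.1 equiv), CH2Cl2, rt
Reagents that add atoms: selenium dioxide O=[Se]=O (catalytic oxygen carrier); tert-butyl hydroperoxide CC(C)(C)OO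
Why: Selenium dioxide allylic oxidation (ene reaction then 2,3-sigmatropic shift) selects the (E)-methyl of the terminal trisubstituted alkene and gives the (E)-2-methylallylic alcohol (future C13–OH) needed for the first epoxidation.

Step 3
Reactants: 3 (2E,6E,10E)-12-(tert-butyldiphenylsilyloxy)-2,6,10-trimethyldodeca-2,6,10-trien-1-ol
Product: 4 [(2S,3S)-3-[(3E,7E)-9-(tert-butyldiphenylsilyloxy)-3,7-dimethylnona-3,7-dienyl]-2-methyloxiran-2-yl]methanol
Conditions: Ti(OiPr)4 (10 mol%), L-(+)-diethyl tartrate (12 mol%), t-BuOOH, 4 Å MS, CH2Cl2, −20 °C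
Reagents that add atoms: tert-butyl hydroperoxide CC(C)(C)OO
Why: Sharpless asymmetric epoxidation touches only the allylic-alcohol alkene, and L-(+)-tartrate gives the (2S,3S)-epoxy alcohol from an (E)-2-methylalk-2-en-1-ol, which sets C11 (S) and C12 (S).

Step 4
Reactants: 4 [(2S,3S)-3-[(3E,7E)-9-(tert-butyldiphenylsilyloxy)-3,7-dimethylnona-3,7-dienyl]-2-methyloxiran-2-yl]methanol
Product: 6 tert-butyl[(2E,6E)-3,7-dimethyl-9-[(2S,3S)-3-methyl-3-(prop-2-enyl)oxiran-2-yl]nona-2,6-dienyloxy]diphenylsilane, via epoxy triflate 5 (not isolated)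
Conditions: Tf2O, 2,6-lutidine, CH2Cl2, −78 °C; then CH2=CHMgBr, CuI (20 mol%), THF, −78 to −40 °C
Reagents that add atoms: vinylmagnesium bromide C=C[Mg]Br
Why: Copper-catalysed Grignard coupling with a primary triflate (SN2 at C13) is much faster at −78 °C than attack on the trisubstituted oxirane, so the C13–C14 bond forms with both oxirane stereocentres untouched.

Step 5
Reactants: 6 tert-butyl[(2E,6E)-3,7-dimethyl-9-[(2S,3S)-3-methyl-3-(prop-2-enyl)oxiran-2-yl]nona-2,6-dienyloxy]diphenylsilane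
Product: 7 (2E,6E)-3,7-dimethyl-9-[(2S,3S)-3-methyl-3-(prop-2-enyl)oxiran-2-yl]nona-2,6-dien-1-ol
Conditions: Bu4NF, THF, 0 °C to rt
Reagents that add atoms: none
Why: Fluoride desilylation frees the C2 allylic alcohol without affecting the epoxide or the alkenes.

Step 6
Reactants: 7 (2E,6E)-3,7-dimethyl-9-[(2S,3S)-3-methyl-3-(prop-2-enyl)oxiran-2-yl]nona-2,6-dien-1-ol
Product: 8 [(2S,3S)-3-methyl-3-[(3E)-4-methyl-6-[(2S,3S)-3-methyl-3-(prop-2-enyl)oxiran-2-yl]hex-3-enyl]oxiran-2-yl]methanol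
Conditions: Ti(OiPr)4 (10 mol%), L-(+)-diethyl tartrate (12 mol%), t-BuOOH, 4 Å MS, CH2Cl2, −20 °C
Reagents that add atoms: tert-butyl hydroperoxide CC(C)(C)OO
Why: A second Sharpless asymmetric epoxidation with the same tartrate epoxidises only the geraniol-type allylic alcohol alkene and gives the (3S,4S)-epoxide by reagent control (as geraniol gives the (2S,3S)-epoxide), leaving the C7=C8 and terminal alkenes alone.

Step 7
Reactants: 8 [(2S,3S)-3-methyl-3-[(3E)-4-methyl-6-[(2S,3S)-3-methyl-3-(prop-2-enyl)oxiran-2-yl]hex-3-enyl]oxiran-2-yl]methanol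
Product: 9 (2R,3S,6E)-3,7-dimethyl-9-[(2S,3S)-3-methyl-3-(prop-2-enyl)oxiran-2-yl]non-6-ene-1,2,3-triol
Conditions: 0.5 M NaOH, t-BuOH/H2O, 70 °C
Reagents that add atoms: water O (delivered as hydroxide)
Why: Payne rearrangement (the C2 alkoxide opens the oxirane at C3 with inversion) followed by hydroxide attack at the terminal carbon of the rearranged epoxide inverts C3 to R and keeps the C4–O bond (S), while the isolated C11–C12 epoxide has no neighbouring alkoxide and is inert to dilute base.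

Step 8
Reactants: 9 (2R,3S,6E)-3,7-dimethyl-9-[(2S,3S)-3-methyl-3-(prop-2-enyl)oxiran-2-yl]non-6-ene-1,2,3-triol
Product: 10 (2R,3S,6E)-2,3-dihydroxy-3,7-dimethyl-9-[(2S,3S)-3-methyl-3-(prop-2-enyl)oxiran-2-yl]non-6-enyl 4-methylbenzenesulfonate
Conditions: TsCl, Et3N, Bu2SnO (2 mol%), CH2Cl2, 0 °C
Reagents that add atoms: 4-methylbenzenesulfonyl chloride Cc1ccc(cc1)S(=O)(=O)Cl
Why: Tin-acetal-catalysed sulfonylation of a 1,2-diol is selective for the primary hydroxyl over the secondary and tertiary ones.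

Step 9
Reactants: 10 (2R,3S,6E)-2,3-dihydroxy-3,7-dimethyl-9-[(2S,3S)-3-methyl-3-(prop-2-enyl)oxiran-2-yl]non-6-enyl 4-methylbenzenesulfonate
Product: 12 (4R,5S,8E)-5,9-dimethyl-11-[(2S,3S)-3-methyl-3-(prop-2-enyl)oxiran-2-yl]undeca-1,8-diene-4,5-diol, via terminal epoxide 11 (not isolated)
Conditions: CH2=CHMgBr (5 equiv), CuI (20 mol%), THF, −30 °C to rt
Reagents that add atoms: vinylmagnesium bromide C=C[Mg]Br
Why: The C3 alkoxide closes onto the tosylate to a monosubstituted epoxide (C3 retained), which the vinyl cuprate opens at the unhindered C2 far faster than it touches the trisubstituted epoxide, giving the homoallylic C3 alcohol.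

Step 10
Reactants: 12 (4R,5S,8E)-5,9-dimethyl-11-[(2S,3S)-3-methyl-3-(prop-2-enyl)oxiran-2-yl]undeca-1,8-diene-4,5-diol
Product: 13 (3R,4S,7E,11S,12S)-11,12-epoxy-4,8,12-trimethylcyclotetradeca-1(14),7-diene-3,4-diol
Conditions: first-generation Grubbs catalyst RuCl2(PCy3)2(=CHPh) (10 mol%), CH2Cl2 (1 mM), 40 °C
Reagents that add atoms: none
Why: Ring-closing metathesis of the two monosubstituted alkenes closes the 14-membered ring at C1=C14, the first-generation catalyst does not engage the trisubstituted C7=C8 alkene, and the E/Z ratio of the new alkene does not matter because it is consumed in step 12.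

Step 11
Reactants: 13 (3R,4S,7E,11S,12S)-11,12-epoxy-4,8,12-trimethylcyclotetradeca-1(14),7-diene-3,4-diol
Product: 14 (3R,4S,7E,11S,12S)-3-(2-bromo-1,1-diethoxyethoxy)-11,12-epoxy-4,8,12-trimethylcyclotetradeca-1(14),7-dien-4-ol
Conditions: CH2=C(OEt)2, NBS, 2,6-lutidine, CH2Cl2, −78 to −20 °C
Reagents that add atoms: 1,1-diethoxyethene C=C(OCC)OCC; N-bromosuccinimide BrN1C(=O)CCC1=O
Why: Bromoalkoxylation of a ketene acetal, in which NBS brominates the very electron-rich ketene acetal well before any ring alkene and the less hindered secondary C3 hydroxyl captures the dialkoxycarbenium ion, gives the mixed α-bromo orthoester.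

Step 12
Reactants: 14 (3R,4S,7E,11S,12S)-3-(2-bromo-1,1-diethoxyethoxy)-11,12-epoxy-4,8,12-trimethylcyclotetradeca-1(14),7-dien-4-ol
Product: 17 (1R,3R,4S,7E,11S,12S)-11,12-epoxy-4-hydroxy-17-norcembr-7-en-16,3-olide, via cyclic orthoester 15 (not isolated), via hydroxy ethyl ester 16 (not isolated)
Conditions: Bu3SnH (slow addition), AIBN, PhH (5 mM), 80 °C; then AcOH/THF/H2O, rt; then PPTS (cat.), PhH, 50 °C
Reagents that add atoms: water O
Why: Proposed new method: an α-bromo orthoester serves as a radical tether already at the carboxylic-acid oxidation level – bromine abstraction gives a primary β-oxygenated alkyl radical (electronically like a haloacetal radical and free of the s-trans ester preference that slows α-halo ester cyclisations) that adds 6-exo-trig to C1 of the ring alkene through a chair transition state with the C3–C4 and C1–C14 bonds equatorial, which sets C1 (R, cis to C3), after which the C14 radical takes hydrogen from Bu3SnH and the 2,2-diethoxyoxane is hydrolysed by mild acid to the hydroxy ester that closes to the δ-lactone; the closest known reaction type is the Ueno–Stork bromoacetal radical cyclisation, which stops at the acetal oxidation level.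

Step 13
Reactants: 17 (1R,3R,4S,7E,11S,12S)-11,12-epoxy-4-hydroxy-17-norcembr-7-en-16,3-olide
Product: 18 (1R,3R,4S,7E,11S,12S,15S)-11,12-epoxy-4-hydroxycembr-7-en-16,3-olide
Conditions: LiN(iPr)2 (2.2 equiv), THF, −78 °C; then MeI
Reagents that add atoms: iodomethane CI
Why: Alkylation of the δ-lactone enolate (formed beside the C4 lithium alkoxide) occurs anti to the neighbouring C1 substituent and gives the 15S, all-equatorial methyl lactone, which is also the thermodynamic epimer.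

Step 14
Reactants: 18 (1R,3R,4S,7E,11S,12S,15S)-11,12-epoxy-4-hydroxycembr-7-en-16,3-olide
Product: 19 (1R,3R,4S,6E,8S,11S,12S,15S)-11,12-epoxy-8-hydroperoxy-4-hydroxycembr-6-en-16,3-olide
Conditions: O2, tetraphenylporphyrin (cat.), visible light, CH2Cl2, 0 °C; chromatographic separation
Reagents that add atoms: dioxygen O=O
Why: Schenck ene reaction of singlet oxygen with the only remaining alkene puts oxygen on C8 from the exposed face of the macrocycle and removes a C6 hydrogen from the more crowded side of the alkene (cis effect), giving the tertiary allylic hydroperoxide with a 6E alkene; the C8 configuration is under substrate control and is not predicted here.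

## Compound list

1 | (2E,6E)-farnesol, (2E,6E)-3,7,11-trimethyldodeca-2,6,10-trien-1-ol | OC/C=C(C)/CC/C=C(C)/CCC=C(C)C | starting material
2 | tert-butyl(diphenyl)[(2E,6E)-3,7,11-trimethyldodeca-2,6,10-trienyloxy]silane | CC(C)(C)[Si](c1ccccc1)(c1ccccc1)OC/C=C(C)/CC/C=C(C)/CCC=C(C)C | intermediate
3 | (2E,6E,10E)-12-(tert-butyldiphenylsilyloxy)-2,6,10-trimethyldodeca-2,6,10-trien-1-ol | CC(C)(C)[Si](c1ccccc1)(c1ccccc1)OC/C=C(C)/CC/C=C(C)/CC/C=C(C)/CO | intermediate
4 | [(2S,3S)-3-[(3E,7E)-9-(tert-butyldiphenylsilyloxy)-3,7-dimethylnona-3,7-dienyl]-2-methyloxiran-2-yl]methanol | CC(C)(C)[Si](c1ccccc1)(c1ccccc1)OC/C=C(C)/CC/C=C(C)/CC[C@@H]1O[C@@]1(C)CO | intermediate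
5 | [(2S,3S)-3-[(3E,7E)-9-(tert-butyldiphenylsilyloxy)-3,7-dimethylnona-3,7-dienyl]-2-methyloxiran-2-yl]methyl trifluoromethanesulfonate | CC(C)(C)[Si](c1ccccc1)(c1ccccc1)OC/C=C(C)/CC/C=C(C)/CC[C@@H]1O[C@@]1(C)COS(=O)(=O)C(F)(F)F | intermediate (not isolated)
6 | tert-butyl[(2E,6E)-3,7-dimethyl-9-[(2S,3S)-3-methyl-3-(prop-2-enyl)oxiran-2-yl]nona-2,6-dienyloxy]diphenylsilane | CC(C)(C)[Si](c1ccccc1)(c1ccccc1)OC/C=C(C)/CC/C=C(C)/CC[C@@H]1O[C@@]1(C)CC=C | intermediate
7 | (2E,6E)-3,7-dimethyl-9-[(2S,3S)-3-methyl-3-(prop-2-enyl)oxiran-2-yl]nona-2,6-dien-1-ol | OC/C=C(C)/CC/C=C(C)/CC[C@@H]1O[C@@]1(C)CC=C | intermediate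
8 | [(2S,3S)-3-methyl-3-[(3E)-4-methyl-6-[(2S,3S)-3-methyl-3-(prop-2-enyl)oxiran-2-yl]hex-3-enyl]oxiran-2-yl]methanol | OC[C@@H]1O[C@@]1(C)CC/C=C(C)/CC[C@@H]2O[C@@]2(C)CC=C | intermediate
9 | (2R,3S,6E)-3,7-dimethyl-9-[(2S,3S)-3-methyl-3-(prop-2-enyl)oxiran-2-yl]non-6-ene-1,2,3-triol | OC[C@@H](O)[C@@](C)(O)CC/C=C(C)/CC[C@@H]1O[C@@]1(C)CC=C | intermediate
10 | (2R,3S,6E)-2,3-dihydroxy-3,7-dimethyl-9-[(2S,3S)-3-methyl-3-(prop-2-enyl)oxiran-2-yl]non-6-enyl 4-methylbenzenesulfonate | Cc1ccc(cc1)S(=O)(=O)OC[C@@H](O)[C@@](C)(O)CC/C=C(C)/CC[C@@H]1O[C@@]1(C)CC=C | intermediate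
11 | (2S,5E)-6-methyl-8-[(2S,3S)-3-methyl-3-(prop-2-enyl)oxiran-2-yl]-2-[(2R)-oxiran-2-yl]oct-5-en-2-ol | C1O[C@H]1[C@@](C)(O)CC/C=C(C)/CC[C@@H]2O[C@@]2(C)CC=C | intermediate (not isolated)
12 | (4R,5S,8E)-5,9-dimethyl-11-[(2S,3S)-3-methyl-3-(prop-2-enyl)oxiran-2-yl]undeca-1,8-diene-4,5-diol | C=CC[C@@H](O)[C@@](C)(O)CC/C=C(C)/CC[C@@H]1O[C@@]1(C)CC=C | intermediate
13 | (3R,4S,7E,11S,12S)-11,12-epoxy-4,8,12-trimethylcyclotetradeca-1(14),7-diene-3,4-diol (E/Z mixture at C1=C14) | C1=CC[C@@H](O)[C@@](C)(O)CC/C=C(C)/CC[C@@H]2O[C@@]2(C)C1 | intermediate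
14 | (3R,4S,7E,11S,12S)-3-(2-bromo-1,1-diethoxyethoxy)-11,12-epoxy-4,8,12-trimethylcyclotetradeca-1(14),7-dien-4-ol | C1=CC[C@@H](OC(OCC)(OCC)CBr)[C@@](C)(O)CC/C=C(C)/CC[C@@H]2O[C@@]2(C)C1 | intermediate
15 | (1R,3R,4S,7E,11S,12S)-16,16-diethoxy-3,16:11,12-diepoxy-17-norcembr-7-en-4-ol | C1C(OCC)(OCC)O[C@@H]2C[C@H]1CC[C@]1(C)O[C@H]1CC/C(C)=C/CC[C@]2(C)O | intermediate (not isolated)
16 | ethyl [(1R,3R,4S,7E,11S,12S)-11,12-epoxy-3,4-dihydroxy-4,8,12-trimethylcyclotetradec-7-enyl]acetate | CCOC(=O)C[C@H]1C[C@@H](O)[C@@](C)(O)CC/C=C(C)/CC[C@@H]2O[C@@]2(C)CC1 | intermediate (not isolated)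
17 | (1R,3R,4S,7E,11S,12S)-11,12-epoxy-4-hydroxy-17-norcembr-7-en-16,3-olide | C1C(=O)O[C@@H]2C[C@H]1CC[C@]1(C)O[C@H]1CC/C(C)=C/CC[C@]2(C)O | intermediate
18 | (1R,3R,4S,7E,11S,12S,15S)-11,12-epoxy-4-hydroxycembr-7-en-16,3-olide | C[C@@H]1C(=O)O[C@@H]2C[C@H]1CC[C@]1(C)O[C@H]1CC/C(C)=C/CC[C@]2(C)O | intermediate
19 | (1R,3R,4S,6E,8S,11S,12S,15S)-11,12-epoxy-8-hydroperoxy-4-hydroxycembr-6-en-16,3-olide (CNP0297487.4) | C[C@@H]1C(=O)O[C@@H]2C[C@H]1CC[C@]1(C)O[C@H]1CC[C@](C)(OO)/C=C/C[C@]2(C)O | target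

## Step count and risk

Total step count: 14. Longest linear sequence: 14 (fully linear from 1).

The three steps most likely to fail:

**Step 12 (the proposed new step).** The bromo orthoester may be too labile to survive handling, and 1,5-hydrogen transfer from the allylic C2–H can compete with the 6-exo addition to an unactivated ring alkene. The cis relationship of C1 and C3 rests on a chair transition-state argument only. The fallback is the known Ueno–Stork sequence, which moves the tether to the acetal oxidation level and adds a separate oxidation. It sets out from 13: ethyl vinyl ether and NBS (2,6-lutidine, CH2Cl2, −78 °C) give the bromoacetal F1; Bu3SnH/AIBN in benzene at 80 °C closes it to the cyclic ethyl acetal F2; aqueous acetic acid in THF hydrolyses this to the lactol F3; TEMPO/PhI(OAc)2 oxidises the lactol and the sequence comes back to the route at 17.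

**Step 14.** Free singlet oxygen can also abstract a C19 hydrogen (giving the 7-hydroperoxy-8(19)-ene regioisomer) and can attack either face of C7=C8, so the 8S tertiary hydroperoxide may be a minor product. The fallback replaces any hydrogen-bond guidance by the free C4 hydroxyl with steric shielding of that face. It sets out from 18: Et3SiOTf/2,6-lutidine (CH2Cl2, −78 °C) gives the triethylsilyl ether F4; the same sensitised photo-oxygenation on this substrate gives the silyl ether hydroperoxide F5; HF·pyridine in THF removes the silyl group and the sequence comes back to the route at 19.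

**Step 4.** The triflate carbon is flanked by a fully substituted oxirane carbon, so copper-mediated SN2 may be slow and the cuprate may instead open the epoxide at C11. The fallback brings in the two carbons as a slim sp nucleophile and makes the alkene afterwards. It sets out from 4: the triflate 5 is made as before and treated with LiC≡CSiMe3 in THF/DMPU at −78 °C to give the silyl alkyne F6; K2CO3 in MeOH gives the terminal alkyne F7; semi-hydrogenation with H2 over Pd/CaCO3 poisoned with Pb(OAc)2 and quinoline comes back to the route at 6.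

Further compounds
F1 | step 12 | (3R,4S,7E,11S,12S)-3-(2-bromo-1-ethoxyethoxy)-11,12-epoxy-4,8,12-trimethylcyclotetradeca-1(14),7-dien-4-ol (acetal epimers) | C1=CC[C@@H](OC(OCC)CBr)[C@@](C)(O)CC/C=C(C)/CC[C@@H]2O[C@@]2(C)C1
F2 | step 12 | (1R,3R,4S,7E,11S,12S)-16-ethoxy-3,16:11,12-diepoxy-17-norcembr-7-en-4-ol (anomers) | C1C(OCC)O[C@@H]2C[C@H]1CC[C@]1(C)O[C@H]1CC/C(C)=C/CC[C@]2(C)O
F3 | step 12 | (1R,3R,4S,7E,11S,12S)-3,16:11,12-diepoxy-17-norcembr-7-ene-4,16-diol (anomers) | C1C(O)O[C@@H]2C[C@H]1CC[C@]1(C)O[C@H]1CC/C(C)=C/CC[C@]2(C)O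
F4 | step 14 | (1R,3R,4S,7E,11S,12S,15S)-11,12-epoxy-4-(triethylsilyloxy)cembr-7-en-16,3-olide | C[C@@H]1C(=O)O[C@@H]2C[C@H]1CC[C@]1(C)O[C@H]1CC/C(C)=C/CC[C@]2(C)O[Si](CC)(CC)CC
F5 | step 14 | (1R,3R,4S,6E,8S,11S,12S,15S)-11,12-epoxy-8-hydroperoxy-4-(triethylsilyloxy)cembr-6-en-16,3-olide | C[C@@H]1C(=O)O[C@@H]2C[C@H]1CC[C@]1(C)O[C@H]1CC[C@](C)(OO)/C=C/C[C@]2(C)O[Si](CC)(CC)CC
F6 | step 4 | tert-butyl[(2E,6E)-3,7-dimethyl-9-[(2S,3S)-3-methyl-3-(3-trimethylsilylprop-2-ynyl)oxiran-2-yl]nona-2,6-dienyloxy]diphenylsilane | CC(C)(C)[Si](c1ccccc1)(c1ccccc1)OC/C=C(C)/CC/C=C(C)/CC[C@@H]1O[C@@]1(C)CC#C[Si](C)(C)C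
F7 | step 4 | tert-butyl[(2E,6E)-3,7-dimethyl-9-[(2S,3S)-3-methyl-3-(prop-2-ynyl)oxiran-2-yl]nona-2,6-dienyloxy]diphenylsilane | CC(C)(C)[Si](c1ccccc1)(c1ccccc1)OC/C=C(C)/CC/C=C(C)/CC[C@@H]1O[C@@]1(C)CC#C
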